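**Plan**

- Numbering: ring C is O1, C2, C3, C4(=O), C4a, C8a; ring A is the benzo ring; ring B is the aryl group on C2. The enabling feature is that O1 links aromatic C8a of ring A to the stereogenic benzylic carbon C2, so O1 and the C2 configuration can be brought in together as the hydroxyl of one enantiopure secondary alcohol that is arylated at oxygen.
- Retrosynthetic cuts, in order: C4=O back to a C4 carbinol; the O1–C8a aryl ether bond (bromine on C8a); both carbinols back to a 1,3-diketone; the C3–C4 bond (aldol of a ring A aldehyde with the methyl ketone of ring B, then oxidation); the C4–C4a bond (formylation of 1-bromo-3,5-dimethoxybenzene).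
- Forward: rings A and B are bought as arenes, the C2–C3–C4 chain is joined by the aldol, and ring C is closed in the fifth of six steps.
- Stereochemistry: C2 (S), the only stereocentre of the target, is set by ruthenium transfer hydrogenation with the (S,S)-TsDPEN ligand and its C–O bond is never broken afterwards. The C4 carbinol set in the same step is temporary and is oxidised away at the end.

Key step: step 5

Assumption: in step 4 the first hydride is taken to go to the less hindered carbonyl beside ring B; the opposite order would give the same diol. In the open-chain compounds C1 is the later C4 and C3 the later C2.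

**Route**

Step 1
Reactants: 1 1-bromo-3,5-dimethoxybenzene
Product: 3 2-bromo-4,6-dimethoxybenzaldehyde, via aryl iminium salt 2 (not isolated)
Conditions: POCl3 (1.5 equiv), DMF, 0 → 90 °C; then ice/H2O
Reagents that add atoms: N,N-dimethylformamide, CN(C)C=O (formyl carbon); water, O (carbonyl oxygen)
Why: Vilsmeier–Haack formylation, in which the chloroiminium ion from DMF and POCl3 should attack the position para to one methoxy group and ortho to the other, which is less crowded than the position between the two methoxy groups, so that the formyl group enters next to bromine as ring A requires, and water then hydrolyses the iminium salt.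

Step 2
Reactants: 3 2-bromo-4,6-dimethoxybenzaldehyde; 4 2,3,4-trimethoxyacetophenone
Product: 6 racemic 3-(2-bromo-4,6-dimethoxyphenyl)-3-hydroxy-1-(2,3,4-trimethoxyphenyl)propan-1-one, via lithium enolate 5 (not isolated)
Conditions: 4 (1.1 equiv), LiN(iPr)2 (1.05 equiv), THF, −78 °C; then 3, −78 °C; AcOH, −78 °C
Reagents that add atoms: none
Why: Directed crossed aldol addition, in which the kinetic lithium enolate of the methyl ketone adds to the non-enolisable aldehyde to form the C3–C4 bond and cold protonation of the chelated aldolate is meant to forestall retro-aldol cleavage and dehydration; the new carbinol is racemic and is removed in step 3.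

Step 3
Reactants: 6 racemic 3-(2-bromo-4,6-dimethoxyphenyl)-3-hydroxy-1-(2,3,4-trimethoxyphenyl)propan-1-one
Product: 7 1-(2-bromo-4,6-dimethoxyphenyl)-3-(2,3,4-trimethoxyphenyl)propane-1,3-dione
Conditions: 2-iodoxybenzoic acid (IBX, 1.5 equiv), DMSO, rt
Reagents that add atoms: none
Why: IBX oxidation of a β-hydroxy ketone to the 1,3-diketone, a reagent expected to stop at the diketone without attacking its central methylene, under near-neutral conditions that should not ionise the methoxy-activated benzylic carbinol before it becomes a carbonyl.

Step 4
Reactants: 7 1-(2-bromo-4,6-dimethoxyphenyl)-3-(2,3,4-trimethoxyphenyl)propane-1,3-dione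
Product: 9 (1S,3S)-1-(2-bromo-4,6-dimethoxyphenyl)-3-(2,3,4-trimethoxyphenyl)propane-1,3-diol, via (3S)-hydroxy ketone 8 (not isolated)
Conditions: RuCl(p-cymene)[(S,S)-TsDPEN] (5 mol %), HCO2H/Et3N (1:1), DMF, 40 °C
Reagents that add atoms: none
Why: Noyori–Ikariya asymmetric transfer hydrogenation of a 1,3-diaryl-1,3-diketone to the anti-1,3-diol, in which the Ru–H/N–H pair of the (S,S)-TsDPEN complex delivers hydride to each aryl ketone in the sense known to give S carbinols from acetophenone-type ketones, first at the less hindered carbonyl (the later C2) and then beside ring A; a wrongly set centre ends up mainly in the separable syn diol, so the anti diol should be enriched further, and the 1:1 formate salt keeps the medium near neutral so the benzylic carbinols are not ionised.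

Step 5
Reactants: 9 (1S,3S)-1-(2-bromo-4,6-dimethoxyphenyl)-3-(2,3,4-trimethoxyphenyl)propane-1,3-diol
Product: 10 (2S,4S)-5,7-dimethoxy-2-(2,3,4-trimethoxyphenyl)-3,4-dihydro-2H-chromen-4-ol
Conditions: CuI (10 mol %), 3,4,7,8-tetramethyl-1,10-phenanthroline (20 mol %), Cs2CO3 (2 equiv), toluene (0.05 M), 110 °C, Ar
Reagents that add atoms: none
Why: Cs2CO3 turns the C3 hydroxyl of the diol (the later C2 oxygen) into a phenanthroline-bound alkoxide of monovalent copper, the C–Br bond of ring A is activated at that centre (oxidative addition to a trivalent copper aryl alkoxide or an equivalent concerted path), and C–O reductive elimination forms O1–C8a and returns monovalent copper. The closest known reaction type is the copper/phenanthroline Ullmann-type etherification of aryl halides with aliphatic alcohols, including its intramolecular use for chromans. Ring C closes as a six-membered benzo-fused ether by attack of the tethered alkoxide oxygen on C8a, formally a 6-exo closure since the breaking C–Br bond lies outside the new ring, by way of a seven-membered copper-containing cycle. No stereocentre is created: the C–O bonds at C2 and C4 are never broken, so both configurations from step 4 are carried over and the 2,4-cis flavan-4-ol should result. The step needs the C2 hydroxyl to react rather than the C4 hydroxyl or a second molecule, which ring size (the C4 oxygen could reach C8a only through a four-membered ring) and dilution secure. Copper is preferred to palladium because its secondary benzylic alkoxide is not prone to beta-hydride elimination, and C4 is kept as a carbinol so that no base-labile β-hydroxy ketone meets the carbonate.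

Step 6
Reactants: 10 (2S,4S)-5,7-dimethoxy-2-(2,3,4-trimethoxyphenyl)-3,4-dihydro-2H-chromen-4-ol
Product: 11 (2S)-5,7-dimethoxy-2-(2,3,4-trimethoxyphenyl)-2,3-dihydro-4H-chromen-4-one
Conditions: Dess–Martin periodinane (1.2 equiv), pyridine (3 equiv), CH2Cl2, 0 °C
Reagents that add atoms: none
Why: Dess–Martin oxidation of the secondary benzylic C4 carbinol to the aryl ketone, fast at 0 °C and buffered with pyridine so that neither acid (ionisation at C4 or C2) nor strong base (enolisation at C3 and opening of the O1–C2 bond, which would racemise C2) acts on the product; C2 takes no part and should keep its S configuration.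

**Compound list**

1 | 1-bromo-3,5-dimethoxybenzene | COc1cc(Br)cc(OC)c1 | starting material
2 | N-[(2-bromo-4,6-dimethoxyphenyl)methylidene]-N-methylmethanaminium dichlorophosphate | COc1cc(OC)c(C=[N+](C)C)c(Br)c1.[O-]P(=O)(Cl)Cl | intermediate
3 | 2-bromo-4,6-dimethoxybenzaldehyde | COc1cc(OC)c(C=O)c(Br)c1 | intermediate
4 | 2,3,4-trimethoxyacetophenone, 1-(2,3,4-trimethoxyphenyl)ethan-1-one | CC(=O)c1ccc(OC)c(OC)c1OC | starting material
5 | lithium 1-(2,3,4-trimethoxyphenyl)ethen-1-olate | [Li+].[O-]C(=C)c1ccc(OC)c(OC)c1OC | intermediate
6 | racemic 3-(2-bromo-4,6-dimethoxyphenyl)-3-hydroxy-1-(2,3,4-trimethoxyphenyl)propan-1-one | COc1cc(OC)c(C(O)CC(=O)c2ccc(OC)c(OC)c2OC)c(Br)c1 | intermediate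
7 | 1-(2-bromo-4,6-dimethoxyphenyl)-3-(2,3,4-trimethoxyphenyl)propane-1,3-dione | COc1cc(OC)c(C(=O)CC(=O)c2ccc(OC)c(OC)c2OC)c(Br)c1 | intermediate
8 | (3S)-1-(2-bromo-4,6-dimethoxyphenyl)-3-hydroxy-3-(2,3,4-trimethoxyphenyl)propan-1-one | O[C@H](c1ccc(OC)c(OC)c1OC)CC(=O)c1c(OC)cc(OC)cc1Br | intermediate
9 | (1S,3S)-1-(2-bromo-4,6-dimethoxyphenyl)-3-(2,3,4-trimethoxyphenyl)propane-1,3-diol | O[C@H](c1ccc(OC)c(OC)c1OC)C[C@H](O)c1c(OC)cc(OC)cc1Br | intermediate
10 | (2S,4S)-5,7-dimethoxy-2-(2,3,4-trimethoxyphenyl)-3,4-dihydro-2H-chromen-4-ol (2,4-cis) | COc1cc(OC)c2c(c1)O[C@H](c1ccc(OC)c(OC)c1OC)C[C@@H]2O | intermediate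
11 | (2S)-5,7-dimethoxy-2-(2,3,4-trimethoxyphenyl)-2,3-dihydro-4H-chromen-4-one | COc1cc(OC)c2c(c1)O[C@H](c1ccc(OC)c(OC)c1OC)CC2=O | target

**Step count and risks**

Total step count: 6. Longest linear sequence: 6 steps (1 → 3 → 6 → 7 → 9 → 10 → 11; ketone 4 enters at step 2).

Steps most likely to fail:

Step 4. Hydride transfer to the di-ortho-substituted carbonyl beside ring A may be slow or poorly face-selective, so that the reduction stalls at the mono-reduced stage and long reaction times invite retro-aldol cleavage. The fallback gives up control of that carbinol, which step 6 destroys anyway, at the price of carrying epimer pairs. It sets out from 6 and omits step 3. Transfer hydrogenation of the unhindered ketone of 6 with RuCl(p-cymene)[(S,S)-TsDPEN] and HCO2H/Et3N should give (1RS,3S)-1-(2-bromo-4,6-dimethoxyphenyl)-3-(2,3,4-trimethoxyphenyl)propane-1,3-diol F1, with C3 set S by the catalyst. The conditions of step 5 should then close ring C to (2S,4RS)-5,7-dimethoxy-2-(2,3,4-trimethoxyphenyl)-3,4-dihydro-2H-chromen-4-ol F2. The conditions of step 6 should take both epimers to one ketone, and the route is rejoined at 11.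

Step 5. Copper may be held as a chelate between the two hydroxyls, bromine may be lost reductively from C8a, or etherification between two molecules may compete. The fallback sets out from 9 and comes back at 10, changing the metal and the mechanism: Pd(OAc)2 with 2-(di-tert-butylphosphino)-1,1'-binaphthyl and Cs2CO3 in toluene at 70 °C. Here the C–Br bond adds to zerovalent palladium, the alkoxide binds, and the bulky phosphine speeds C–O reductive elimination from the divalent palladium aryl alkoxide ahead of beta-hydride elimination. This is the known palladium-catalysed intramolecular aryl etherification of secondary alcohols, which keeps the carbinol configuration. No new compound is made.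

Step 2. The aldol addition to a hindered, electron-rich aldehyde may reverse, or the adduct may dehydrate to the chalcone on work-up or chromatography. The fallback replaces the aldol and step 3 by an acylation; it sets out from 3 and comes back at 7. Pinnick oxidation (NaClO2, NaH2PO4, 2-methyl-2-butene, t-BuOH/H2O) should give 2-bromo-4,6-dimethoxybenzoic acid F3. Oxalyl chloride with catalytic DMF in CH2Cl2 should give 2-bromo-4,6-dimethoxybenzoyl chloride F4. Soft-enolisation C-acylation of ketone 4 with F4 (MgBr2·OEt2, iPr2NEt, CH2Cl2, rt) should then give diketone 7 directly.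

**Further compounds**

F1 | step 4 | (1RS,3S)-1-(2-bromo-4,6-dimethoxyphenyl)-3-(2,3,4-trimethoxyphenyl)propane-1,3-diol, both C1 epimers | O[C@H](c1ccc(OC)c(OC)c1OC)CC(O)c1c(OC)cc(OC)cc1Br
F2 | step 4 | (2S,4RS)-5,7-dimethoxy-2-(2,3,4-trimethoxyphenyl)-3,4-dihydro-2H-chromen-4-ol, both C4 epimers | COc1cc(OC)c2c(c1)O[C@H](c1ccc(OC)c(OC)c1OC)CC2O
F0 | step 5 | none | none
F3 | step 2 | 2-bromo-4,6-dimethoxybenzoic acid | COc1cc(OC)c(C(=O)O)c(Br)c1
F4 | step 2 | 2-bromo-4,6-dimethoxybenzoyl chloride | COc1cc(OC)c(C(Cl)=O)c(Br)c1
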